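**Strategy.** The trans-fused hydroazulene is traced back to a cis-decalin. The structure shows an oxygenated C4 in the seven-membered ring next to ring-fusion carbon C3a, whose partner C8a is the methyl-bearing quaternary centre (azulene numbering): the footprint of a stereospecific pinacol-type 1,2-shift. In an all-cis 1,2,8a-trioxygenated 4a-methyldecalin 1-mesylate, C4a migrates from C8a to C1; this contracts the cyclohexane that carries the isopropyl carbinol to the cyclopentane C1–C2–C3–C3a–C8a and, in the same event, enlarges the other ring to the cycloheptenone with the trans ring fusion. The decalin comes from an auxiliary-controlled Robinson annulation; no protecting group is needed.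

Key step: step 7

Remark on numbering: hydroazulenes are numbered as azulenes (C3 isopropyl carbinol, C3a/C8a ring fusion, C4 ester carbon, C7 allylic carbinol), decalins as naphthalenes.
Assumption: commercial 2,5-dimethylcyclohexanone is a mixture of stereoisomers; its C5 centre (C7 of 6–8) is erased in step 3 and is left undefined in the SMILES of 1 and 4–8.

Step 1
Reactants: 1 2,5-dimethylcyclohexan-1-one; 2 (R)-1-phenylethan-1-amine; 3 but-3-en-2-one
Product: 6 (2S)-2,5-dimethyl-2-(3-oxobutyl)cyclohexan-1-one (C5 epimers), via chiral ketimine 4 (not isolated), via Michael adduct ketimine 5 (not isolated)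
Conditions: 2, cat. TsOH, PhMe, reflux (−H2O); 3, THF, rt; 20% aq AcOH, rt
Reagents that add atoms: but-3-en-2-one (3), C=CC(C)=O; water, O (carbonyl oxygen on hydrolysis of the imine)
Why: Auxiliary-controlled Michael addition of the more substituted secondary enamine tautomer of 4 through an aza-ene-like chair transition state, in which the enone should approach the face away from the phenyl group and so set the quaternary centre as S.

Step 2
Reactants: 6 (2S)-2,5-dimethyl-2-(3-oxobutyl)cyclohexan-1-one
Product: 8 (4aS)-4a,7-dimethyl-4,4a,5,6,7,8-hexahydronaphthalen-2(3H)-one (C7 epimers), via cis-fused ketol 7 (not isolated)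
Conditions: NaOMe, MeOH, 60 °C
Reagents that add atoms: none
Why: Intramolecular aldol condensation, the second half of a Robinson annulation: the methyl ketone enolate closes the six-membered ring on the ring carbonyl and the ketol loses water to the conjugated enone, the quaternary centre being untouched.

Step 3
Reactants: 8 (4aS)-4a,7-dimethyl-4,4a,5,6,7,8-hexahydronaphthalen-2(3H)-one
Product: 9 (4aS)-4a,7-dimethyl-4,4a,5,6-tetrahydronaphthalen-2(3H)-one
Conditions: chloranil, t-BuOH, reflux
Reagents that add atoms: none
Why: Quinone dehydrogenation (hydride abstraction from C7 of the dienol) should give the linearly conjugated 1(8a),7-dienone as it does with 4-en-3-ones, so both C7 epimers converge on one compound and the double bond of the later cycloheptene is in place.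

Step 4
Reactants: 9 (4aS)-4a,7-dimethyl-4,4a,5,6-tetrahydronaphthalen-2(3H)-one; 10 isopropylmagnesium chloride
Product: 11 (2R,4aS)-4a,7-dimethyl-2-(propan-2-yl)-2,3,4,4a,5,6-hexahydronaphthalen-2-ol
Conditions: i-PrMgCl, anhydrous CeCl3, THF, −78 → 0 °C; aq NH4Cl
Reagents that add atoms: isopropylmagnesium chloride (10), CC(C)[Mg]Cl
Why: Organocerium 1,2-addition (no enolisation, reduction or 1,6-addition), in which the isopropyl group should enter axially on the face opposite the angular methyl group, as nucleophiles do with 4a-methyl octalones, so the new hydroxyl is cis to that methyl group (2R) and the minor epimer is removed by chromatography.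

Step 5
Reactants: 11 (2R,4aS)-4a,7-dimethyl-2-(propan-2-yl)-2,3,4,4a,5,6-hexahydronaphthalen-2-ol
Product: 13 (1S,2R,4aS,8aR)-4a,7-dimethyl-2-(propan-2-yl)-1,2,3,4,4a,5,6,8a-octahydronaphthalene-1,2,8a-triol (three hydroxyls cis to each other and to the 4a-methyl group), via osmate ester TMEDA chelate 12 (not isolated)
Conditions: OsO4 (1.0 equiv), TMEDA, CH2Cl2, −78 °C; aq Na2SO3, THF, 60 °C
Reagents that add atoms: osmium tetroxide, O=[Os](=O)(=O)=O
Why: Hydrogen-bond-directed syn-dihydroxylation with the OsO4·TMEDA complex: the tertiary allylic hydroxyl should deliver the oxidant to the neighbouring C1=C8a bond on its own face (1S,8aR), while one equivalent of reagent leaves the remote C7=C8 bond alone.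

Step 6
Reactants: 13 the all-cis triol; 14 methanesulfonyl chloride
Product: 15 (1S,2R,4aS,8aR)-2,8a-dihydroxy-4a,7-dimethyl-2-(propan-2-yl)-1,2,3,4,4a,5,6,8a-octahydronaphthalen-1-yl methanesulfonate
Conditions: MsCl, Et3N, CH2Cl2, −20 → 0 °C
Reagents that add atoms: methanesulfonyl chloride (14), CS(=O)(=O)Cl
Why: Chemoselective sulfonylation of the only secondary hydroxyl, which is equatorial in the preferred chair (isopropyl equatorial, the two tertiary hydroxyls 1,3-diaxial), while the tertiary alcohols do not react; no stereocentre changes.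

Step 7
Reactants: 15 the C1 mesylate
Product: 16 (3R,3aR,8aS)-3-hydroxy-6,8a-dimethyl-3-(propan-2-yl)-2,3,3a,7,8,8a-hexahydroazulen-4(1H)-one (trans-fused)
Conditions: Et3Al (3 equiv), CH2Cl2, −78 → 0 °C; aq Rochelle salt
Reagents that add atoms: none
Why: Pinacol-type (semipinacol) rearrangement of a β-hydroxy mesylate promoted by an organoaluminium reagent, the classical hydronaphthalene-to-hydroazulene shift: the C8a aluminium alkoxide pushes, C4a migrates from C8a to C1 and mesylate leaves in one concerted antiperiplanar event. Neither new ring is closed by a cyclisation in Baldwin's sense: the new bond C1–C4a closes the cyclopentane (contraction of the six-membered ring by expulsion of C8a) and the cycloheptenone (one-carbon enlargement of the other six-membered ring) in a single suprafacial 1,2-alkyl shift through a three-centre transition state. C3a (old C1) is set by inversion at the mesylate carbon and C8a (old C4a) migrates with retention, so the all-cis precursor should give the trans ring fusion with the C3 hydroxyl cis to the angular methyl group; C3 itself is not touched. The step needs migration of C4a and not of C3 (push from the C2 alkoxide) or of C8: the equatorial C1–O bond is antiperiplanar to C8a–C4a in the only low-energy chair, the quaternary C4a has the higher migratory aptitude and the allylic C8a alkoxide leads to a conjugated enone, whereas C8 is gauche to the leaving group. A Lewis-acidic, non-basic promoter at low temperature is chosen so that C3a, now α to the ketone, is not epimerised and the β-hydroxy ketone does not open by retro-aldol cleavage.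

Step 8
Reactants: 16 the trans-fused hydroxy enone
Product: 17 (3R,3aS,4S,8aS)-6,8a-dimethyl-3-(propan-2-yl)-1,2,3,3a,4,7,8,8a-octahydroazulene-3,4-diol
Conditions: Me4NBH(OAc)3, MeCN/AcOH, −20 °C
Reagents that add atoms: none
Why: Evans–Saksena hydroxyl-directed reduction: the β-oriented C3 hydroxyl binds the acetoxyborohydride and should deliver hydride to the β-face of the C4 carbonyl, giving the 4α-alcohol (4S) by 1,2-reduction only.

Step 9
Reactants: 17 the 3,4-diol; 18 4-methoxybenzoyl chloride
Product: 19 (3R,3aS,4S,8aS)-3-hydroxy-6,8a-dimethyl-3-(propan-2-yl)-1,2,3,3a,4,7,8,8a-octahydroazulen-4-yl 4-methoxybenzoate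
Conditions: 18, Et3N, DMAP, CH2Cl2, 0 °C → rt
Reagents that add atoms: 4-methoxybenzoyl chloride (18), COc1ccc(C(Cl)=O)cc1
Why: DMAP-catalysed acylation (nucleophilic catalysis) of the secondary allylic alcohol, the tertiary C3 hydroxyl being too hindered to react; no stereocentre is involved.

Step 10
Reactants: 19 the 4-methoxybenzoate
Product: 20 (3R,3aS,4S,7R,8aR)-3,7-dihydroxy-6,8a-dimethyl-3-(propan-2-yl)-1,2,3,3a,4,7,8,8a-octahydroazulen-4-yl 4-methoxybenzoate (target)
Conditions: SeO2 (0.5 equiv), t-BuOOH, CH2Cl2, rt
Reagents that add atoms: tert-butyl hydroperoxide, CC(C)(C)OO (terminal source of the new oxygen atom, relayed by selenium dioxide, O=[Se]=O)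
Why: Riley allylic hydroxylation (ene reaction, then [2,3]-sigmatropic shift) at the ring methylene on the more substituted alkene carbon (CH2 before CH3), in which selenium should add to C5 anti to the 4α-ester so that the suprafacial shift places the hydroxyl on the β-face of C7 (7R).

**Compound list**
1 | 2,5-dimethylcyclohexan-1-one (mixture of stereoisomers) | CC1CCC(C)C(=O)C1 | starting material
2 | (R)-1-phenylethan-1-amine | C[C@@H](N)c1ccccc1 | starting material
3 | but-3-en-2-one (methyl vinyl ketone) | C=CC(C)=O | starting material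
4 | N-[(1R)-1-phenylethyl]-2,5-dimethylcyclohexan-1-imine (chiral ketimine, not isolated) | CC1CCC(C)C(=N[C@H](C)c2ccccc2)C1 | intermediate
5 | (2S)-Michael adduct ketimine: N-[(1R)-1-phenylethyl]imine of 6 at the ring carbonyl (not isolated) | CC1CC[C@@](C)(CCC(C)=O)C(=N[C@H](C)c2ccccc2)C1 | intermediate
6 | (2S)-2,5-dimethyl-2-(3-oxobutyl)cyclohexan-1-one (C5 epimers) | CC1CC[C@@](C)(CCC(C)=O)C(=O)C1 | intermediate
7 | (4aS,8aS)-8a-hydroxy-4a,7-dimethyloctahydronaphthalen-2(1H)-one, cis-fused ketol (C7 epimers, not isolated) | CC1CC[C@@]2(C)CCC(=O)C[C@@]2(O)C1 | intermediate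
8 | (4aS)-4a,7-dimethyl-4,4a,5,6,7,8-hexahydronaphthalen-2(3H)-one (C7 epimers) | CC1CC[C@@]2(C)CCC(=O)C=C2C1 | intermediate
9 | (4aS)-4a,7-dimethyl-4,4a,5,6-tetrahydronaphthalen-2(3H)-one | CC1=CC2=CC(=O)CC[C@]2(C)CC1 | intermediate
10 | isopropylmagnesium chloride | CC(C)[Mg]Cl | starting material
11 | (2R,4aS)-4a,7-dimethyl-2-(propan-2-yl)-2,3,4,4a,5,6-hexahydronaphthalen-2-ol | CC1=CC2=C[C@](O)(C(C)C)CC[C@]2(C)CC1 | intermediate
12 | osmium(VI) ester of triol 13 through O1 and O8a, dioxo, TMEDA chelate (not isolated) | O1[C@]23C=C(C)CC[C@@]2(C)CC[C@@](O)(C(C)C)[C@@H]3O[Os-2]14(=O)(=O)[N+](C)(C)CC[N+]4(C)C | intermediate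
13 | (1S,2R,4aS,8aR)-4a,7-dimethyl-2-(propan-2-yl)-1,2,3,4,4a,5,6,8a-octahydronaphthalene-1,2,8a-triol | O[C@]12C=C(C)CC[C@@]1(C)CC[C@@](O)(C(C)C)[C@@H]2O | intermediate
14 | methanesulfonyl chloride | CS(=O)(=O)Cl | starting material
15 | (1S,2R,4aS,8aR)-2,8a-dihydroxy-4a,7-dimethyl-2-(propan-2-yl)-1,2,3,4,4a,5,6,8a-octahydronaphthalen-1-yl methanesulfonate | O[C@]12C=C(C)CC[C@@]1(C)CC[C@@](O)(C(C)C)[C@@H]2OS(C)(=O)=O | intermediate
16 | (3R,3aR,8aS)-3-hydroxy-6,8a-dimethyl-3-(propan-2-yl)-2,3,3a,7,8,8a-hexahydroazulen-4(1H)-one | O=C1C=C(C)CC[C@@]2(C)CC[C@@](O)(C(C)C)[C@H]12 | intermediate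
17 | (3R,3aS,4S,8aS)-6,8a-dimethyl-3-(propan-2-yl)-1,2,3,3a,4,7,8,8a-octahydroazulene-3,4-diol | O[C@H]1C=C(C)CC[C@@]2(C)CC[C@@](O)(C(C)C)[C@H]12 | intermediate
18 | 4-methoxybenzoyl chloride | COc1ccc(C(Cl)=O)cc1 | starting material
19 | (3R,3aS,4S,8aS)-3-hydroxy-6,8a-dimethyl-3-(propan-2-yl)-1,2,3,3a,4,7,8,8a-octahydroazulen-4-yl 4-methoxybenzoate | COc1ccc(C(=O)O[C@H]2C=C(C)CC[C@@]3(C)CC[C@@](O)(C(C)C)[C@H]23)cc1 | intermediate
20 | (3R,3aS,4S,7R,8aR)-3,7-dihydroxy-6,8a-dimethyl-3-(propan-2-yl)-1,2,3,3a,4,7,8,8a-octahydroazulen-4-yl 4-methoxybenzoate | COc1ccc(C(=O)O[C@H]2C=C(C)[C@H](O)C[C@@]3(C)CC[C@@](O)(C(C)C)[C@H]23)cc1 | target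

Total step count: 10. Longest linear sequence: 10 steps (1 → 20).

**Steps most likely to fail**

1. Step 7 (key step). What may go wrong: the C2 alkoxide takes over the push so that C3 migrates (contraction to an acylcyclopentane), or the aluminium aldolate of the product opens by retro-aldol cleavage or epimerises at C3a. Fallback, from 15 back to 16: the less hindered tertiary hydroxyl at C2 (its neighbour is a methylene, that of the C8a hydroxyl is the quaternary C4a) is silylated with TESOTf/2,6-lutidine at −78 °C to the 2-O-triethylsilyl ether of the mesylate F1. The same Et3Al-promoted 1,2-shift can then only be driven by the C8a alkoxide and should give the 3-O-triethylsilyl trans-hydroazulenone F2, which has no free aldol hydroxyl. HF·pyridine in THF then frees the C3 hydroxyl and gives 16.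

2. Step 5. What may go wrong: osmylation on the wrong face (the bulky OsO4·TMEDA complex has to approach the face that carries the angular methyl group) or at the C7=C8 bond. Fallback, from 11 back to 13: hydroxyl-directed epoxidation with VO(acac)2/t-BuOOH, a small oxidant that follows the allylic hydroxyl and reacts only at the allylic alkene, gives the syn 1,8a-epoxy alcohol F3 (a vinyl epoxide). Pd(0)-catalysed insertion of CO2 (Pd2(dba)3, P(Oi-Pr)3, CO2, THF) opens the allylic C8a–O bond and recloses with net retention to the cis-fused 1,8a-cyclic carbonate F4. K2CO3 in MeOH then releases triol 13.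

3. Step 10. What may go wrong: slow ene reaction of an alkene deactivated by the allylic ester, over-oxidation to the enone, competing oxidation of the C6 methyl group, or delivery of oxygen to the α-face of C7. Fallback, from 19 back to 20: allylic oxidation to the ketone (CrO3·3,5-dimethylpyrazole, CH2Cl2, −20 °C) gives the 7-oxo enone ester F5. Luche reduction (NaBH4, CeCl3·7H2O, MeOH, −78 °C), with hydride attack anti to the angular 8a-methyl group, should then give the 7β-alcohol 20.

**Further compounds**
F1 | step 7 | 2-O-triethylsilyl ether of mesylate 15 | O[C@]12C=C(C)CC[C@@]1(C)CC[C@@](O[Si](CC)(CC)CC)(C(C)C)[C@@H]2OS(C)(=O)=O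
F2 | step 7 | 3-O-triethylsilyl ether of hydroazulenone 16 | O=C1C=C(C)CC[C@@]2(C)CC[C@@](O[Si](CC)(CC)CC)(C(C)C)[C@H]12
F3 | step 5 | syn 1,8a-epoxide of dienol 11 (oxirane on the face of the C2 hydroxyl and the 4a-methyl group) | O1[C@]23C=C(C)CC[C@@]2(C)CC[C@@](O)(C(C)C)[C@@H]31
F4 | step 5 | cis-fused 1,8a-cyclic carbonate of triol 13 | O=C1O[C@]23C=C(C)CC[C@@]2(C)CC[C@@](O)(C(C)C)[C@@H]3O1
F5 | step 10 | 7-oxo analogue of ester 19 (6-en-7-one) | COc1ccc(C(=O)O[C@H]2C=C(C)C(=O)C[C@@]3(C)CC[C@@](O)(C(C)C)[C@H]23)cc1
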